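**Retrosynthetic overview**
1. Target 33 ← removal of five MOM groups from (2S)-flavanone 32 ← transfer-hydrogenative kinetic resolution of the C2-epimer mixture 31 ← oxa-Michael closure of 2'-hydroxychalcone 30. Ring C is the only ring formed, and it is formed last.
2. Chalcone 30 ← late Claisen–Schmidt union of ring A acetophenone 22 and ring B aldehyde 28.
3. 22 ← ortho-lithiation/acetylation and SEM removal from 18 ← Negishi coupling of aryl iodide 10 with (S)-lavandulylzinc iodide 17.
4. 17 ← Evans deconjugative alkylation of a senecioyl imide with prenyl bromide, then LiBH4 reduction and iodination.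
5. Rings A and B both come from resorcinol: MOM protection, directed ortho-lithiation, and Ir-catalysed C–H borylation/oxidation to add the third oxygen.

Assumption: (S)-4-benzyloxazolidin-2-one is used as a recoverable chiral auxiliary; it is listed as a reagent in step 6 and leaves again in step 8.

Abbreviations: MOM = methoxymethyl; SEM = 2-(trimethylsilyl)ethoxymethyl; prenyl = 3-methylbut-2-en-1-yl; (R)-lavandulyl = (2R)-5-methyl-2-(prop-1-en-2-yl)hex-4-en-1-yl; B2pin2 = bis(pinacolato)diboron; SPhos = 2-dicyclohexylphosphino-2',6'-dimethoxybiphenyl; TsDPEN = N-tosyl-1,2-diphenylethane-1,2-diamine.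

**Route**

Step 1
Reactants: 1 resorcinol
Product: 2 1,3-bis(methoxymethoxy)benzene
Conditions: MOMCl, NaH, DMF, 0 °C → rt
Reagents that add atoms: chloromethyl methyl ether (MOMCl), COCCl
Why: Williamson-type O-alkylation of both phenoxides installs MOM groups that later direct ortho-lithiation.

Step 2
Reactants: 2 1,3-bis(methoxymethoxy)benzene; 3 prenyl bromide
Product: 5 1,3-bis(methoxymethoxy)-2-prenylbenzene, via 2,6-bis(methoxymethoxy)phenyllithium 4 (not isolated)
Conditions: n-BuLi, THF, 0 °C; then CuBr·SMe2 (10 mol %), 3, −78 °C → rt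
Reagents that add atoms: none
Why: Directed ortho-metalation occurs at the carbon flanked by both OMOM groups, and copper-catalysed SN2 allylation of the aryllithium with prenyl bromide follows.

Step 3
Reactants: 5 1,3-bis(methoxymethoxy)-2-prenylbenzene
Product: 7 3,5-bis(methoxymethoxy)-4-prenylphenol, via aryl pinacol boronate 6 (not isolated)
Conditions: B2pin2, [Ir(OMe)(cod)]2 (1.5 mol %), 4,4'-di-tert-butyl-2,2'-bipyridine (3 mol %), THF, 60 °C; then 30% aq. H2O2, NaOH, 0 °C
Reagents that add atoms: hydrogen peroxide, OO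
Why: Sterically controlled Ir-catalysed aromatic C–H borylation hits the only C–H without an ortho substituent (para to prenyl), and alkaline peroxide oxidises the boronate to the phenol without epoxidising the trisubstituted alkene.

Step 4
Reactants: 7 3,5-bis(methoxymethoxy)-4-prenylphenol
Product: 8 3,5-bis(methoxymethoxy)-4-prenylphenyl SEM ether
Conditions: SEMCl, NaH, DMF, 0 °C → rt
Reagents that add atoms: 2-(trimethylsilyl)ethoxymethyl chloride (SEMCl), C[Si](C)(C)CCOCCl
Why: Williamson etherification puts a fluoride-labile SEM group, orthogonal to MOM, on the oxygen that will become O1.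

Step 5
Reactants: 8 3,5-bis(methoxymethoxy)-4-prenylphenyl SEM ether
Product: 10 2-iodo-3,5-bis(methoxymethoxy)-4-prenylphenyl SEM ether, via ortho-lithiated SEM ether 9 (not isolated)
Conditions: n-BuLi, THF, 0 °C; then I2, −78 °C
Reagents that add atoms: iodine, II
Why: Directed ortho-metalation between OSEM and OMOM (the two open positions are equivalent) followed by iodinolysis of the aryllithium gives the cross-coupling handle.

Step 6
Reactants: 11 3-methylbut-2-enoyl chloride
Product: 12 (4S)-4-benzyl-3-(3-methylbut-2-enoyl)oxazolidin-2-one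
Conditions: (S)-4-benzyloxazolidin-2-one, n-BuLi, THF, −78 °C; then 11, −78 → 0 °C
Reagents that add atoms: (S)-4-benzyloxazolidin-2-one (chiral auxiliary), O=C1N[C@@H](Cc2ccccc2)CO1
Why: N-acylation of the lithiated oxazolidinone by the acid chloride (nucleophilic acyl substitution) attaches the Evans auxiliary.

Step 7
Reactants: 12 (4S)-4-benzyl-3-(3-methylbut-2-enoyl)oxazolidin-2-one; 3 prenyl bromide
Product: 14 (4S)-4-benzyl-3-[(2S)-5-methyl-2-(prop-1-en-2-yl)hex-4-enoyl]oxazolidin-2-one, via sodium (Z)-dienolate 13 (not isolated)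
Conditions: NaN(SiMe3)2, THF, −78 °C; then 3, −78 → −40 °C
Reagents that add atoms: none
Why: In this Evans asymmetric deconjugative alkylation, γ-deprotonation gives the chelated Z-dienolate, which is alkylated at the α-carbon on the face opposite the benzyl group, setting the (2S) centre that becomes the (R)-lavandulyl centre and unveiling the isopropenyl group.

Step 8
Reactants: 14 (4S)-4-benzyl-3-[(2S)-5-methyl-2-(prop-1-en-2-yl)hex-4-enoyl]oxazolidin-2-one
Product: 15 (2S)-5-methyl-2-(prop-1-en-2-yl)hex-4-en-1-ol [(S)-lavandulol]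
Conditions: LiBH4, H2O (1 equiv), Et2O, 0 °C
Reagents that add atoms: none
Why: Reductive cleavage of the imide by LiBH4 gives the primary alcohol without epimerising the α-centre and releases the auxiliary for recovery.

Step 9
Reactants: 15 (S)-lavandulol
Product: 16 (3S)-3-(iodomethyl)-2,6-dimethylhepta-1,5-diene [(S)-lavandulyl iodide]
Conditions: I2, PPh3, imidazole, CH2Cl2, 0 °C → rt
Reagents that add atoms: iodine, II
Why: Appel-type iodination proceeds by SN2 at the primary carbon and leaves the adjacent stereocentre untouched.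

Step 10
Reactants: 16 (S)-lavandulyl iodide; 10 2-iodo-3,5-bis(methoxymethoxy)-4-prenylphenyl SEM ether
Product: 18 3,5-bis(methoxymethoxy)-2-[(R)-lavandulyl]-4-prenylphenyl SEM ether, via (S)-lavandulylzinc iodide 17 (not isolated)
Conditions: 16, Zn dust, LiCl, THF, 40 °C; then 10, Pd(OAc)2 (3 mol %), SPhos (6 mol %), THF, rt → 50 °C
Reagents that add atoms: none
Why: In this Negishi sp3–sp2 cross-coupling, zinc inserts into the primary C–I bond without affecting the β-stereocentre, and the zerovalent palladium/SPhos catalyst formed from Pd(OAc)2 couples the primary alkylzinc with the hindered electron-rich aryl iodide faster than β-hydride elimination.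

Step 11
Reactants: 18 3,5-bis(methoxymethoxy)-2-[(R)-lavandulyl]-4-prenylphenyl SEM ether; 19 N-methoxy-N-methylacetamide
Product: 21 1-{2-(SEM-oxy)-4,6-bis(methoxymethoxy)-3-[(R)-lavandulyl]-5-prenylphenyl}ethan-1-one, via hexasubstituted aryllithium 20 (not isolated)
Conditions: n-BuLi, THF, 0 °C; then 19, −78 °C → rt
Reagents that add atoms: none
Why: Directed ortho-metalation at the last ring C–H (between OSEM and OMOM) is followed by Weinreb amide acylation, whose chelated tetrahedral intermediate prevents over-addition.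

Step 12
Reactants: 21 1-{2-(SEM-oxy)-4,6-bis(methoxymethoxy)-3-[(R)-lavandulyl]-5-prenylphenyl}ethan-1-one
Product: 22 1-{2-hydroxy-4,6-bis(methoxymethoxy)-3-[(R)-lavandulyl]-5-prenylphenyl}ethan-1-one
Conditions: Bu4NF, THF/DMPU, 50 °C
Reagents that add atoms: none
Why: Fluoride-induced fragmentation of the SEM acetal frees only the oxygen flanked by the acetyl and lavandulyl groups, because MOM ethers are inert to fluoride.

Step 13
Reactants: 2 1,3-bis(methoxymethoxy)benzene
Product: 24 3,5-bis(methoxymethoxy)phenol, via aryl pinacol boronate 23 (not isolated)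
Conditions: B2pin2, [Ir(OMe)(cod)]2 (1.5 mol %), 4,4'-di-tert-butyl-2,2'-bipyridine (3 mol %), THF, 60 °C; then 30% aq. H2O2, NaOH, 0 °C
Reagents that add atoms: hydrogen peroxide, OO
Why: Ir-catalysed C–H borylation is sterically directed to C5 (meta to both OMOM groups), and oxidation of the boronate gives the phloroglucinol oxygenation pattern.

Step 14
Reactants: 24 3,5-bis(methoxymethoxy)phenol
Product: 25 1,3,5-tris(methoxymethoxy)benzene
Conditions: MOMCl, NaH, DMF, 0 °C → rt
Reagents that add atoms: chloromethyl methyl ether (MOMCl), COCCl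
Why: Williamson-type MOM protection of the remaining phenol gives a symmetric, base-stable ring B precursor.

Step 15
Reactants: 25 1,3,5-tris(methoxymethoxy)benzene; 26 N,N-dimethylformamide
Product: 28 2,4,6-tris(methoxymethoxy)benzaldehyde, via 2,4,6-tris(methoxymethoxy)phenyllithium 27 (not isolated)
Conditions: n-BuLi, THF, 0 °C; then 26, 0 °C → rt; aq. NH4Cl
Reagents that add atoms: none
Why: Directed ortho-metalation between two OMOM groups (all three ring positions are equivalent) and Bouveault-type formylation of the aryllithium with DMF give the aldehyde.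

Step 16
Reactants: 22 1-{2-hydroxy-4,6-bis(methoxymethoxy)-3-[(R)-lavandulyl]-5-prenylphenyl}ethan-1-one; 28 2,4,6-tris(methoxymethoxy)benzaldehyde
Product: 30 (E)-1-{2-hydroxy-4,6-bis(methoxymethoxy)-3-[(R)-lavandulyl]-5-prenylphenyl}-3-[2,4,6-tris(methoxymethoxy)phenyl]prop-2-en-1-one, via β-hydroxy ketone aldol adduct 29 (not isolated)
Conditions: KOH, EtOH/H2O, rt, 48 h
Reagents that add atoms: none
Why: In this Claisen–Schmidt aldol condensation the methyl ketone enolate adds to the non-enolisable aldehyde and the aldol dehydrates by E1cB to the conjugated E-enone, joining the two aromatic fragments.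

Step 17
Reactants: 30 (E)-2'-hydroxychalcone
Product: 31 5,7-bis(methoxymethoxy)-8-[(R)-lavandulyl]-6-prenyl-2-[2,4,6-tris(methoxymethoxy)phenyl]chroman-4-one as a 1:1 mixture of the (2S) and (2R) epimers
Conditions: NaOAc, EtOH, reflux (recovered 30 recycled)
Reagents that add atoms: none
Why: Intramolecular oxa-Michael addition of the only free phenoxide closes ring C with the lavandulyl group at C8, and the new C2 centre forms without control, so both epimers result.

Step 18
Reactants: 31 penta-MOM flavanone (C2-epimer mixture)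
Product: 32 (2S)-5,7-bis(methoxymethoxy)-8-[(R)-lavandulyl]-6-prenyl-2-[2,4,6-tris(methoxymethoxy)phenyl]chroman-4-one
Conditions: RuCl(p-cymene)[(R,R)-TsDPEN] (3 mol %), HCO2H/Et3N (5:2), EtOAc, 30 °C, stopped at about 50–55% conversion; chromatography
Reagents that add atoms: none
Why: This Noyori-type asymmetric transfer hydrogenation acts as a kinetic resolution, since the (R,R)-catalyst reduces the (2R)-epimer to the cis-(2R,4R)-flavan-4-ol (hydride anti to the 2-aryl group) while the mismatched (2S)-epimer is recovered, so C2 is selected here and not created.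

Step 19
Reactants: 32 (2S)-penta-MOM flavanone
Product: 33 (2S)-5,7-dihydroxy-8-[(2R)-5-methyl-2-(prop-1-en-2-yl)hex-4-en-1-yl]-6-(3-methylbut-2-en-1-yl)-2-(2,4,6-trihydroxyphenyl)chroman-4-one
Conditions: 3 M aq. HCl, MeOH, 40 °C, stopped at full conversion
Reagents that add atoms: none
Why: Acid-catalysed acetal solvolysis (transacetalisation to dimethoxymethane) removes all five MOM groups under conditions mild enough to spare C2 and the prenyl and lavandulyl alkenes.

**Compound list**
1 | resorcinol | Oc1cccc(O)c1 | starting material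
2 | 1,3-bis(methoxymethoxy)benzene | COCOc1cccc(OCOC)c1 | intermediate
3 | prenyl bromide (1-bromo-3-methylbut-2-ene) | CC(C)=CCBr | starting material
4 | 2,6-bis(methoxymethoxy)phenyllithium | [Li]c1c(OCOC)cccc1OCOC | intermediate (not isolated)
5 | 1,3-bis(methoxymethoxy)-2-prenylbenzene | COCOc1cccc(OCOC)c1CC=C(C)C | intermediate
6 | 2-[3,5-bis(methoxymethoxy)-4-prenylphenyl]-4,4,5,5-tetramethyl-1,3,2-dioxaborolane | COCOc1cc(B2OC(C)(C)C(C)(C)O2)cc(OCOC)c1CC=C(C)C | intermediate (not isolated)
7 | 3,5-bis(methoxymethoxy)-4-prenylphenol | COCOc1cc(O)cc(OCOC)c1CC=C(C)C | intermediate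
8 | 3,5-bis(methoxymethoxy)-4-prenylphenyl SEM ether | COCOc1cc(OCOCC[Si](C)(C)C)cc(OCOC)c1CC=C(C)C | intermediate
9 | 2-lithio derivative of 8 (lithium between OSEM and OMOM) | COCOc1cc(OCOCC[Si](C)(C)C)c([Li])c(OCOC)c1CC=C(C)C | intermediate (not isolated)
10 | 2-iodo-3,5-bis(methoxymethoxy)-4-prenylphenyl SEM ether | COCOc1cc(OCOCC[Si](C)(C)C)c(I)c(OCOC)c1CC=C(C)C | intermediate
11 | 3-methylbut-2-enoyl chloride | CC(C)=CC(Cl)=O | starting material
12 | (4S)-4-benzyl-3-(3-methylbut-2-enoyl)oxazolidin-2-one | CC(C)=CC(=O)N1[C@@H](Cc2ccccc2)COC1=O | intermediate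
13 | sodium (Z)-dienolate of 12 | C=C(C)/C=C(\O[Na])N1[C@@H](Cc2ccccc2)COC1=O | intermediate (not isolated)
14 | (4S)-4-benzyl-3-[(2S)-5-methyl-2-(prop-1-en-2-yl)hex-4-enoyl]oxazolidin-2-one | C=C(C)[C@H](CC=C(C)C)C(=O)N1[C@@H](Cc2ccccc2)COC1=O | intermediate
15 | (2S)-5-methyl-2-(prop-1-en-2-yl)hex-4-en-1-ol, (S)-lavandulol | C=C(C)[C@H](CC=C(C)C)CO | intermediate
16 | (3S)-3-(iodomethyl)-2,6-dimethylhepta-1,5-diene, (S)-lavandulyl iodide | C=C(C)[C@H](CC=C(C)C)CI | intermediate
17 | [(2S)-5-methyl-2-(prop-1-en-2-yl)hex-4-en-1-yl]zinc iodide | C=C(C)[C@H](CC=C(C)C)C[Zn]I | intermediate (not isolated)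
18 | 3,5-bis(methoxymethoxy)-2-[(R)-lavandulyl]-4-prenylphenyl SEM ether | C=C(C)[C@H](CC=C(C)C)Cc1c(OCOCC[Si](C)(C)C)cc(OCOC)c(CC=C(C)C)c1OCOC | intermediate
19 | N-methoxy-N-methylacetamide | CC(=O)N(C)OC | starting material
20 | 6-lithio derivative of 18 (lithium between OSEM and OMOM) | C=C(C)[C@H](CC=C(C)C)Cc1c(OCOCC[Si](C)(C)C)c([Li])c(OCOC)c(CC=C(C)C)c1OCOC | intermediate (not isolated)
21 | 1-{2-(SEM-oxy)-4,6-bis(methoxymethoxy)-3-[(R)-lavandulyl]-5-prenylphenyl}ethan-1-one | C=C(C)[C@H](CC=C(C)C)Cc1c(OCOCC[Si](C)(C)C)c(C(C)=O)c(OCOC)c(CC=C(C)C)c1OCOC | intermediate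
22 | 1-{2-hydroxy-4,6-bis(methoxymethoxy)-3-[(R)-lavandulyl]-5-prenylphenyl}ethan-1-one | C=C(C)[C@H](CC=C(C)C)Cc1c(O)c(C(C)=O)c(OCOC)c(CC=C(C)C)c1OCOC | intermediate
23 | 2-[3,5-bis(methoxymethoxy)phenyl]-4,4,5,5-tetramethyl-1,3,2-dioxaborolane | COCOc1cc(OCOC)cc(B2OC(C)(C)C(C)(C)O2)c1 | intermediate (not isolated)
24 | 3,5-bis(methoxymethoxy)phenol | COCOc1cc(O)cc(OCOC)c1 | intermediate
25 | 1,3,5-tris(methoxymethoxy)benzene | COCOc1cc(OCOC)cc(OCOC)c1 | intermediate
26 | N,N-dimethylformamide | CN(C)C=O | starting material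
27 | 2,4,6-tris(methoxymethoxy)phenyllithium | [Li]c1c(OCOC)cc(OCOC)cc1OCOC | intermediate (not isolated)
28 | 2,4,6-tris(methoxymethoxy)benzaldehyde | O=Cc1c(OCOC)cc(OCOC)cc1OCOC | intermediate
29 | β-hydroxy ketone aldol adduct of 22 and 28 (carbinol centre unspecified, both epimers; lavandulyl R) | C=C(C)[C@H](CC=C(C)C)Cc1c(O)c(C(=O)CC(O)c2c(OCOC)cc(OCOC)cc2OCOC)c(OCOC)c(CC=C(C)C)c1OCOC | intermediate (not isolated)
30 | (E)-1-{2-hydroxy-4,6-bis(methoxymethoxy)-3-[(R)-lavandulyl]-5-prenylphenyl}-3-[2,4,6-tris(methoxymethoxy)phenyl]prop-2-en-1-one | C=C(C)[C@H](CC=C(C)C)Cc1c(O)c(C(=O)/C=C/c2c(OCOC)cc(OCOC)cc2OCOC)c(OCOC)c(CC=C(C)C)c1OCOC | intermediate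
31 | 5,7-bis(methoxymethoxy)-8-[(R)-lavandulyl]-6-prenyl-2-[2,4,6-tris(methoxymethoxy)phenyl]chroman-4-one, 1:1 mixture of C2 epimers (C2 unspecified) | C=C(C)[C@H](CC=C(C)C)Cc1c(OCOC)c(CC=C(C)C)c(OCOC)c2c1OC(c1c(OCOC)cc(OCOC)cc1OCOC)CC2=O | intermediate
32 | (2S)-5,7-bis(methoxymethoxy)-8-[(R)-lavandulyl]-6-prenyl-2-[2,4,6-tris(methoxymethoxy)phenyl]chroman-4-one | C=C(C)[C@H](CC=C(C)C)Cc1c(OCOC)c(CC=C(C)C)c(OCOC)c2c1O[C@H](c1c(OCOC)cc(OCOC)cc1OCOC)CC2=O | intermediate
33 | (2S)-5,7-dihydroxy-8-[(2R)-5-methyl-2-(prop-1-en-2-yl)hex-4-en-1-yl]-6-(3-methylbut-2-en-1-yl)-2-(2,4,6-trihydroxyphenyl)chroman-4-one | C=C(C)[C@H](CC=C(C)C)Cc1c(O)c(CC=C(C)C)c(O)c2c1O[C@H](c1c(O)cc(O)cc1O)CC2=O | target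

**Step count**
Total: 19 steps. Longest linear sequence: 12 steps (steps 1, 2, 3, 4, 5, 10, 11, 12, 16, 17, 18, 19).

**Three steps most likely to fail, with fallbacks**

Step 10 (Negishi coupling). The aryl iodide carries two ortho alkoxy groups and the alkylzinc is β-branched, so slow coupling, protodeiodination or β-hydride elimination could erode the yield. The fallback sets out from alcohol 15 and from aryllithium 9 (generated from 8 exactly as in step 5) and comes back to the route at 18. Alcohol 15 is converted with Tf2O and 2,6-lutidine in CH2Cl2 at −78 °C into (2S)-5-methyl-2-(prop-1-en-2-yl)hex-4-en-1-yl trifluoromethanesulfonate F1. F1 is used at once to alkylate 9 in THF at −78 °C by direct SN2 at the primary carbon, so neither palladium, zinc nor the aryl iodide is needed.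

Step 18 (kinetic resolution). The 5-OMOM group and the bulky 2-aryl group may slow the reduction or lower the selectivity factor, leaving 32 contaminated with its C2 epimer. The fallback sets out from 31 and comes back at 32. Because the two components of 31 are diastereomers, they are separated by preparative HPLC on a cellulose-based chiral stationary phase. The unwanted (2R)-configured penta-MOM flavanone F2 is re-equilibrated to the 1:1 mixture 31 through chalcone 30 under the conditions of step 17 (NaOAc, EtOH, reflux) and recycled, so no catalyst-controlled selectivity is required.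

Step 19 (global MOM removal). Protic acid may cyclise the prenyl or lavandulyl alkene onto a neighbouring phenol, or epimerise C2 by ionising the very electron-rich benzylic C2–O bond. The fallback sets out from 32 and comes back at 33. It replaces protic solvolysis by silyl transacetalisation: Me3SiOTf and 2,2'-bipyridyl in CH2Cl2 at 0 °C convert the five aryl MOM ethers into the pentakis(trimethylsilyl) ether of the target F3 under buffered, non-protic conditions. F3 is then hydrolysed with water at rt to 33.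

**Further compounds**
F1 | step 10 | (2S)-5-methyl-2-(prop-1-en-2-yl)hex-4-en-1-yl trifluoromethanesulfonate | C=C(C)[C@H](CC=C(C)C)COS(=O)(=O)C(F)(F)F
F2 | step 18 | (2R)-5,7-bis(methoxymethoxy)-8-[(R)-lavandulyl]-6-prenyl-2-[2,4,6-tris(methoxymethoxy)phenyl]chroman-4-one | C=C(C)[C@H](CC=C(C)C)Cc1c(OCOC)c(CC=C(C)C)c(OCOC)c2c1O[C@@H](c1c(OCOC)cc(OCOC)cc1OCOC)CC2=O
F3 | step 19 | pentakis(trimethylsilyl) ether of 33 | C=C(C)[C@H](CC=C(C)C)Cc1c(O[Si](C)(C)C)c(CC=C(C)C)c(O[Si](C)(C)C)c2c1O[C@H](c1c(O[Si](C)(C)C)cc(O[Si](C)(C)C)cc1O[Si](C)(C)C)CC2=O
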